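Take the turnover as your unit: one molecule of product made per molecule of catalyst that actually works. Counting in that unit needs the working amount of catalyst, and the charge may not be that amount.

| setting | blue | red | teal | green | violet |
|---|---|---|---|---|---|
| substrate | 80.0 mM | 40.0 mM | 240 mM | 80.0 mM | 80.0 mM |
| partner | 120 mM | 80.0 mM | 120 mM | 120 mM | 120 mM |
| free catalyst | 1.60 mM | 1.60 mM | 1.60 mM | 2.40 mM | 3.30 mM |
| time |  |  |  |  | 15 min |

- blue run (time / min: [substrate] / mM): 2.1: 70.8; 4.3: 64.1; 6.4: 57.1; 8.6: 50.5; 11: 45.3; 13: 40.9; 15: 37.3
- red run (time / min: [substrate] / mM): 2.1: 35.4; 4.3: 30.5; 6.4: 27.4; 8.6: 23.7; 11: 21.1; 13: 18.1; 15: 15.7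
- teal run (time / min: [substrate] / mM): 2.1: 227.1; 4.3: 215.3; 6.4: 205.4; 8.6: 196.1; 11: 186.8; 13: 180.0; 15: 174.8
- green run (time / min: [substrate] / mM): 2.1: 62.3; 4.3: 48.2; 6.4: 37.5; 8.6: 29.0; 11: 21.8; 13: 17.1; 15: 13.0

(each reading ± 0.4 mM)

- reaction order in [partner] at the outset, round the charge of the blue run, defined at two percent of the substrate turned into product
- reaction order in [substrate] at the outset, round the charge of the blue run, defined at two percent of the substrate turned into product (one fixed amount of product, the same in the runs compared)
- the red run starts with 40.0 mM less of substrate and of partner than the blue run, and with no product. Compared where both hold the same amount of substrate, once fifteen percent of what the red run was charged with has turned into product, is the red run faster, slower or alike (within a tenth)?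
- substrate in the violet run at 15 min, as a share of the substrate charged

- Overall: substrate + partner -> product, with free catalyst as catalyst.
- Constant volume, constant temperature.
- What is held in complexes is read along with the free species.
- An order is taken over about fifteen percent of the charge, up and down.

Run the flasks in slow motion, and begin with the first instants, where a part of the charge may already be lost; the later readings tell. The blue run holds 37.3 mM of substrate at 15 min, and the green run holds 37.5 mM at 6.4 min, which is the same within the scatter. So the green run gets there 2.34 times sooner on a charge that is 1.50 times larger, a gain in speed greater than the gain in catalyst. Subtract a fixed amount z from each charge, and call z the dead catalyst: the amount that must go so that equal turnovers mean equal substrate. The two runs then read z = 1.00 mM. The working catalyst, W, is the charge minus z, so W is 0.595 mM in blue, 1.40 mM in green and 2.30 mM in violet.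

Now the middle. Up to its first reading the blue run turns over on average 7.36 min⁻¹ per working catalyst, and over its last interval 3.02 min⁻¹. Tripling the substrate, in teal, raises the early loss by a factor of 1.40, so substrate counts for less than in proportion at these charges.

Then the end, where the violet run lies beyond anything yet read. Equal turnovers mean that its 15 min counts as 24.7 min of the green run, later than the last green reading at 15 min. Substrate is the limiting reagent in violet, charged at less than the partner, so at least 40.0 mM of partner stays through the tail. Between 11 min and 15 min, the green run reads as a decay at 0.129 min⁻¹. Carrying that decay on from 13.0 mM gives my figure for violet, 4.65 % of the charge.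

The forecast, noting that “Product inhibition or catalyst loss would explain this”, gave orders of 0.45 in partner and 0.5 in substrate, called the red run faster, and put violet at 5.5 %, between 2.5 % and 11 %, against my 4.65 %.

The violet run keeps 4.90 % of its substrate at 15 min, with orders of 0.51 in partner and 0.51 in substrate, and the red run comes out faster.

    free catalyst + substrate → loaded catalyst + by-product (172.8 M⁻¹ min⁻¹)
    loaded catalyst + partner → product + free catalyst (114.0 M⁻¹ min⁻¹)
    free catalyst + by-product ⇌ catalyst-by-product complex, settled at all times (9.120 M⁻¹)
    free catalyst + impurity → spent catalyst

In the violet run 76.1 mM of substrate has gone, about 33.1 turnovers on the working catalyst; what z counts is the catalyst that goes to spent catalyst in the scheme. Now use W at the outset rather than at the substrate level where z was read: the blue run makes product at 4.2 mM min⁻¹ where two percent of its substrate has turned, and scaling by W gives 9.88 mM min⁻¹ for the green run, whose simulated rate at that amount of product is 9.5 mM min⁻¹.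

(All runs are calculated for an exercise; noise was put on by code.)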